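**Retrosynthetic overview**

1. The last step frees the ring A phenol from a methyl ether. The pentacycle before it is cut at two bonds at once: C2–C3 of the 2,3-dihydrobenzofuran (ring A side) and the bond from the chroman oxygen to ring B (the aryl carbon next to the furan oxygen).
2. Both bonds form in one anionic cascade from a 4H-1,3-benzodioxin: a ring-contracting [1,2]-Wittig rearrangement (ring oxygen O3 leaves the acetal ring and becomes a tertiary alkoxide on the new quaternary carbon), then SNAr of that alkoxide on an aryl fluoride of ring B.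
3. Enabling feature: the vicinal aryl-O–CH–C(CH3)(aryl)–O unit at the ring fusion. With the benzylic carbon shifted from the methine carbon to its own oxygen, this unit is the acetal of a salicyl-type alcohol and an aldehyde; the ring B carbon that takes the oxygen is ortho to the tetralin carbon, so the alkoxide sits six atoms from a C–F bond.
4. The acetal joins two fragments: a ring A diol (from 2-methoxy-5-methylphenol; chain by B-alkyl Suzuki–Miyaura coupling, acetyl by directed ortho-metalation, carbinol by asymmetric transfer hydrogenation) and a ring B aldehyde (from 2-fluoro-5-methylanisole; methyl centre by asymmetric hydrogenation, 1,4-cis centre by hydroboration).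
5. Ring order: tetralone (Friedel–Crafts), furan (Mizoroki–Heck), 1,3-dioxin (acetalisation), then the dihydrobenzofuran and chroman rings together in the key step.

Key step: step 20

Remark: locants are those of the named ring systems (2,3-dihydro-1-benzofuran for ring A, naphtho[2,3-b]furan for fragment B, 4H-1,3-benzodioxin for the acetal); the iridium ligand enantiomer in step 10 is the one that delivers the S acid.

**Fragment A (steps 1–7)**

Step 1
Reactants: 1 2-methoxy-5-methylphenol
Product: 2 2-hydroxy-3-methoxy-6-methylbenzaldehyde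
Conditions: MgCl2, Et3N, (CH2O)n, MeCN, reflux; then aq HCl
Reagents that add atoms: paraformaldehyde (as formaldehyde), C=O
Why: Magnesium phenoxide-directed ortho-formylation should reach only the free ortho position (between OH and CH3, the other ortho carbon carrying OMe), the hydroxymethyl intermediate being oxidised by a second formaldehyde.

Step 2
Reactants: 2 2-hydroxy-3-methoxy-6-methylbenzaldehyde
Product: 3 2,3-dimethoxy-6-methylbenzaldehyde
Conditions: MeI, K2CO3, DMF, rt
Reagents that add atoms: iodomethane, CI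
Why: Williamson O-methylation of the phenol installs the methyl ether that protects this oxygen until the last step.

Step 3
Reactants: 3 2,3-dimethoxy-6-methylbenzaldehyde
Product: 4 2-ethenyl-3,4-dimethoxy-1-methylbenzene
Conditions: Ph3PCH3Br, KOt-Bu, THF, 0 °C → rt
Reagents that add atoms: methyltriphenylphosphonium bromide, C[P+](c1ccccc1)(c1ccccc1)c1ccccc1.[Br-]
Why: Wittig methylenation of a non-enolisable aldehyde should proceed despite the two ortho substituents because the ylide is small.

Step 4
Reactants: 4 2-ethenyl-3,4-dimethoxy-1-methylbenzene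
Product: 6 1,2-dimethoxy-4-methyl-3-[(3E)-pent-3-en-1-yl]benzene, via B-alkyl-9-BBN adduct 5 (not isolated)
Conditions: 9-BBN (9-borabicyclo[3.3.1]nonane), THF, 0 °C → rt; then (E)-1-bromoprop-1-ene, Pd(dppf)Cl2 (3 mol %), aq K3PO4, DMF, 50 °C
Reagents that add atoms: 9-BBN, B1C2CCCC1CCC2 (boron of 5 only); (E)-1-bromoprop-1-ene, C/C=C/Br
Why: Anti-Markovnikov hydroboration of the styrene followed by B-alkyl Suzuki–Miyaura coupling should give the pentenyl chain with retention of the E geometry of the alkenyl bromide.

Step 5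
Reactants: 6 1,2-dimethoxy-4-methyl-3-[(3E)-pent-3-en-1-yl]benzene
Product: 8 1-{2,3-dimethoxy-5-methyl-4-[(3E)-pent-3-en-1-yl]phenyl}ethan-1-one, via aryllithium 7 (not isolated)
Conditions: n-BuLi, TMEDA, Et2O, 0 °C; then MeC(O)N(OMe)Me, −78 °C → rt; H2O
Reagents that add atoms: n-BuLi, [Li]CCCC (lithium of 7 only); N-methoxy-N-methylacetamide, CON(C)C(C)=O
Why: Directed ortho-metalation should occur at the only ring hydrogen that is ortho to a methoxy group, and the Weinreb amide acylates the aryllithium without over-addition.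

Step 6
Reactants: 8 1-{2,3-dimethoxy-5-methyl-4-[(3E)-pent-3-en-1-yl]phenyl}ethan-1-one
Product: 9 1-{2-hydroxy-3-methoxy-5-methyl-4-[(3E)-pent-3-en-1-yl]phenyl}ethan-1-one
Conditions: BCl3, CH2Cl2, −78 → 0 °C; H2O
Reagents that add atoms: none
Why: BCl3 should cleave only the methyl ether ortho to the carbonyl group through a six-membered boron chelate, leaving the other methyl ether and the alkene untouched.

Step 7
Reactants: 9 1-{2-hydroxy-3-methoxy-5-methyl-4-[(3E)-pent-3-en-1-yl]phenyl}ethan-1-one
Product: 10 2-[(1R)-1-hydroxyethyl]-6-methoxy-4-methyl-5-[(3E)-pent-3-en-1-yl]phenol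
Conditions: RuCl[(R,R)-TsDPEN](p-cymene) (1 mol %), HCO2H/Et3N (5:2), 30 °C
Reagents that add atoms: none
Why: Asymmetric transfer hydrogenation (Noyori type) of an aryl methyl ketone with the (R,R)-catalyst should deliver hydride to the face that gives the R carbinol, and the isolated alkene is not reduced.

**Fragment B (steps 8–18)**

Step 8
Reactants: 11 2-fluoro-5-methylanisole
Product: 12 1-(5-fluoro-4-methoxy-2-methylphenyl)ethan-1-one
Conditions: AcCl, AlCl3, CH2Cl2, 0 °C → rt; aq HCl
Reagents that add atoms: acetyl chloride, CC(Cl)=O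
Why: Friedel–Crafts acylation should go para to the methoxy group, the strongest director, since the ortho position between OMe and CH3 is hindered.

Step 9
Reactants: 12 1-(5-fluoro-4-methoxy-2-methylphenyl)ethan-1-one
Product: 13 (3E)-4-(5-fluoro-4-methoxy-2-methylphenyl)pent-3-enoic acid
Conditions: Ph3P(CH2CH2CO2H)Br, NaHMDS (2.6 equiv), THF, 0 °C → 50 °C; aq HCl; E isomer by crystallisation
Reagents that add atoms: (2-carboxyethyl)triphenylphosphonium bromide, OC(=O)CC[P+](c1ccccc1)(c1ccccc1)c1ccccc1.[Br-]
Why: Wittig olefination with the carboxylate-bearing ylide should give the β,γ-unsaturated acid, and the E isomer needed for the hydrogenation is secured by crystallisation.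

Step 10
Reactants: 13 (3E)-4-(5-fluoro-4-methoxy-2-methylphenyl)pent-3-enoic acid
Product: 14 (4S)-4-(5-fluoro-4-methoxy-2-methylphenyl)pentanoic acid
Conditions: H2 (6 atm), [Ir(cod)(SIPHOX)]BArF (0.5 mol %; the like diastereomer, enantiomer as required for the S acid), Et3N (0.5 equiv), MeOH, rt
Reagents that add atoms: none
Why: Carboxy-directed iridium-catalysed asymmetric hydrogenation of 4-arylpent-3-enoic acids is an established reaction class, and the catalyst sets the S methyl-bearing centre from which the other centre of fragment B is later relayed.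

Step 11
Reactants: 14 (4S)-4-(5-fluoro-4-methoxy-2-methylphenyl)pentanoic acid
Product: 15 (4S)-8-fluoro-7-methoxy-4,5-dimethyl-3,4-dihydronaphthalen-1(2H)-one
Conditions: P2O5/MeSO3H (Eaton's reagent), 50 °C
Reagents that add atoms: none
Why: Intramolecular Friedel–Crafts acylation can close only at the single free ortho position of the chain-bearing carbon (next to fluorine, meta to OMe as in classical 7-methoxytetralone syntheses), and no bond to the stereocentre is touched.

Step 12
Reactants: 15 (4S)-8-fluoro-7-methoxy-4,5-dimethyl-3,4-dihydronaphthalen-1(2H)-one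
Product: 16 (4S)-8-fluoro-7-hydroxy-4,5-dimethyl-3,4-dihydronaphthalen-1(2H)-one
Conditions: BBr3, CH2Cl2, −78 → 0 °C; H2O
Reagents that add atoms: none
Why: Lewis acid cleavage of the aryl methyl ether should free the phenol that becomes the furan oxygen, the ketone and aryl fluoride being stable to BBr3.

Step 13
Reactants: 16 (4S)-8-fluoro-7-hydroxy-4,5-dimethyl-3,4-dihydronaphthalen-1(2H)-one
Product: 17 (4S)-8-fluoro-7-hydroxy-6-iodo-4,5-dimethyl-3,4-dihydronaphthalen-1(2H)-one
Conditions: NIS, TsOH·H2O (10 mol %), MeCN, rt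
Reagents that add atoms: N-iodosuccinimide, O=C1CCC(=O)N1I
Why: Electrophilic iodination should occur at the single remaining ring hydrogen, which is ortho to the hydroxyl group.

Step 14
Reactants: 17 (4S)-8-fluoro-7-hydroxy-6-iodo-4,5-dimethyl-3,4-dihydronaphthalen-1(2H)-one
Product: 18 (4S)-8-fluoro-6-iodo-4,5-dimethyl-7-(prop-2-en-1-yloxy)-3,4-dihydronaphthalen-1(2H)-one
Conditions: allyl bromide, K2CO3, DMF, rt
Reagents that add atoms: allyl bromide, C=CCBr
Why: Williamson allylation of the phenol supplies the three carbons of the 3-methylfuran.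

Step 15
Reactants: 18 (4S)-8-fluoro-6-iodo-4,5-dimethyl-7-(prop-2-en-1-yloxy)-3,4-dihydronaphthalen-1(2H)-one
Product: 20 (5S)-9-fluoro-3,4,5-trimethyl-6,7-dihydronaphtho[2,3-b]furan-8(5H)-one, via exocyclic methylene isomer 19 (not isolated)
Conditions: Pd(OAc)2 (5 mol %), n-Bu4NCl, Na2CO3, DMF, 80 °C
Reagents that add atoms: none
Why: Intramolecular Mizoroki–Heck reaction (oxidative addition of zerovalent palladium formed from Pd(OAc)2, 5-exo carbopalladation, β-hydride elimination) should give the exocyclic alkene, which isomerises to the aromatic 3-methylfuran while the ketone stays inert.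

Step 16
Reactants: 20 (5S)-9-fluoro-3,4,5-trimethyl-6,7-dihydronaphtho[2,3-b]furan-8(5H)-one
Product: 21 (5S)-9-fluoro-3,4,5-trimethyl-8-methylidene-5,6,7,8-tetrahydronaphtho[2,3-b]furan
Conditions: Ph3PCH3Br, KOt-Bu, THF, rt
Reagents that add atoms: methyltriphenylphosphonium bromide, C[P+](c1ccccc1)(c1ccccc1)c1ccccc1.[Br-]
Why: Wittig methylenation of the aryl ketone should proceed without touching the stereocentre, which is not alpha to the carbonyl group.

Step 17
Reactants: 21 (5S)-9-fluoro-3,4,5-trimethyl-8-methylidene-5,6,7,8-tetrahydronaphtho[2,3-b]furan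
Product: 23 [(5S,8R)-9-fluoro-3,4,5-trimethyl-5,6,7,8-tetrahydronaphtho[2,3-b]furan-8-yl]methanol, via B-alkyl-9-BBN adduct 22 (not isolated)
Conditions: 9-BBN (9-borabicyclo[3.3.1]nonane), THF, 0 °C → rt; then aq NaOH, H2O2, 0 °C
Reagents that add atoms: 9-BBN, B1C2CCCC1CCC2 (boron of 22 only); hydrogen peroxide, OO
Why: Hydroboration–oxidation: 9-BBN should place boron on the exocyclic CH2 and deliver hydrogen to the ring carbon from the face opposite the 5-methyl group (held pseudoaxial by peri strain with the 4-methyl group), which sets the 5,8-cis relationship (8R), and the oxidation retains configuration.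

Step 18
Reactants: 23 [(5S,8R)-9-fluoro-3,4,5-trimethyl-5,6,7,8-tetrahydronaphtho[2,3-b]furan-8-yl]methanol
Product: 24 (5S,8R)-9-fluoro-3,4,5-trimethyl-5,6,7,8-tetrahydronaphtho[2,3-b]furan-8-carbaldehyde
Conditions: Dess–Martin periodinane, pyridine, CH2Cl2, 0 °C; used at once
Reagents that add atoms: none
Why: Dess–Martin oxidation under buffered conditions should give the α-aryl aldehyde without epimerisation when the product is used directly.

**Union, key step and deprotection (steps 19–21)**

Step 19
Reactants: 10 2-[(1R)-1-hydroxyethyl]-6-methoxy-4-methyl-5-[(3E)-pent-3-en-1-yl]phenol; 24 (5S,8R)-9-fluoro-3,4,5-trimethyl-5,6,7,8-tetrahydronaphtho[2,3-b]furan-8-carbaldehyde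
Product: 25 (2R,4R)-2-[(5S,8R)-9-fluoro-3,4,5-trimethyl-5,6,7,8-tetrahydronaphtho[2,3-b]furan-8-yl]-8-methoxy-4,6-dimethyl-7-[(3E)-pent-3-en-1-yl]-4H-1,3-benzodioxine
Conditions: PPTS (10 mol %), MgSO4, benzene, 45 °C
Reagents that add atoms: none
Why: Acid-catalysed acetalisation under equilibrium control should give the 2,4-cis (diequatorial) benzodioxin, so the R carbinol centre fixes the R configuration of the new acetal carbon while the α-centre of the aldehyde is not touched under the mild acid.

Step 20
Reactants: 25 (2R,4R)-2-[(5S,8R)-9-fluoro-3,4,5-trimethyl-5,6,7,8-tetrahydronaphtho[2,3-b]furan-8-yl]-8-methoxy-4,6-dimethyl-7-[(3E)-pent-3-en-1-yl]-4H-1,3-benzodioxine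
Product: 27 O-methyl ether of the target (pentacycle with the ring A phenol as OMe; dihydrobenzofuran C2 R and C3 R, naphthofuran C8 R and C5 S), via tertiary potassium alkoxide 26 (not isolated)
Conditions: s-BuLi (2.6 equiv), TMEDA, THF, −78 → −40 °C; then t-BuOH (1.6 equiv), KOt-Bu (1.5 equiv), DMPU, −40 → 65 °C; H2O
Reagents that add atoms: KOt-Bu, CC(C)(C)[O-].[K+] (potassium of 26 only)
Why: Proposed new method: s-BuLi first lithiates the furan 2-position (a spectator, reprotonated by t-BuOH) and then removes the pseudoaxial benzylic hydrogen at C4 of the dioxin; the α-oxy benzylic carbanion undergoes [1,2]-Wittig rearrangement by homolysis of the O3–C2 acetal bond to a ketyl radical anion and an α-aryloxy radical that stay tethered through O1 and recombine at carbon, so the acetal ring contracts to a 3-oxido-2,3-dihydrobenzofuran (new C2–C3 bond), and after lithium/potassium exchange the tertiary alkoxide displaces the aryl fluoride of ring B (new aryl C–O bond). The closest known reaction type is the [1,2]-Wittig rearrangement of benzylic mixed acetals (O-glycoside to C-glycoside), in which the acetal carbon is the preferred migrating group and keeps its configuration; the ring-contracting variant on a benzodioxin and its telescoping with an SNAr are new. The five-membered ring closes by recombination of the tethered radical pair (formally 5-exo at the ketyl carbon) and the six-membered ring by 6-exo addition–elimination at the fluorinated carbon. The O-bearing methine is expected to keep the acetal configuration (retention at the migrating carbon, relayed from the carbinol centre of step 7), and the quaternary carbon should form on the planar ketyl with the small oxido group cis and the methyl group trans to the bulky tetralinyl substituent; the cis ring fusion then follows because only that alkoxide can reach ring B. The step needs chemoselective deprotonation and substitution at an unactivated fluoroarene: there is no hydrogen ortho to fluorine (no aryne path), excess base covers the acidic furan hydrogen, and the six-membered transition state, the potassium counter-ion and the inductive pull of the adjacent furan oxygen should make the fluoride displacement feasible.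

Step 21
Reactants: 27 O-methyl ether of the target
Product: 28 CNP0281983.1 (target)
Conditions: NaSEt (5 equiv), DMF, 110 °C; then H2O
Reagents that add atoms: none
Why: SN2 demethylation by ethanethiolate should cleave only the methyl ether, because the secondary and tertiary alkyl aryl ethers cannot be attacked at carbon and the alkene and furan are inert to thiolate.

**Compound list**

1 | 2-methoxy-5-methylphenol | COc1ccc(C)cc1O | starting material
2 | 2-hydroxy-3-methoxy-6-methylbenzaldehyde | COc1ccc(C)c(C=O)c1O | intermediate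
3 | 2,3-dimethoxy-6-methylbenzaldehyde | COc1ccc(C)c(C=O)c1OC | intermediate
4 | 2-ethenyl-3,4-dimethoxy-1-methylbenzene | COc1ccc(C)c(C=C)c1OC | intermediate
5 | 9-[2-(2,3-dimethoxy-6-methylphenyl)ethyl]-9-borabicyclo[3.3.1]nonane | COc1ccc(C)c(CCB2C3CCCC2CCC3)c1OC | intermediate
6 | 1,2-dimethoxy-4-methyl-3-[(3E)-pent-3-en-1-yl]benzene | C/C=C/CCc1c(C)ccc(OC)c1OC | intermediate
7 | {2,3-dimethoxy-5-methyl-4-[(3E)-pent-3-en-1-yl]phenyl}lithium | C/C=C/CCc1c(C)cc([Li])c(OC)c1OC | intermediate
8 | 1-{2,3-dimethoxy-5-methyl-4-[(3E)-pent-3-en-1-yl]phenyl}ethan-1-one | C/C=C/CCc1c(C)cc(C(C)=O)c(OC)c1OC | intermediate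
9 | 1-{2-hydroxy-3-methoxy-5-methyl-4-[(3E)-pent-3-en-1-yl]phenyl}ethan-1-one | C/C=C/CCc1c(C)cc(C(C)=O)c(O)c1OC | intermediate
10 | 2-[(1R)-1-hydroxyethyl]-6-methoxy-4-methyl-5-[(3E)-pent-3-en-1-yl]phenol | C/C=C/CCc1c(C)cc([C@@H](C)O)c(O)c1OC | intermediate
11 | 2-fluoro-5-methylanisole (1-fluoro-2-methoxy-4-methylbenzene) | COc1cc(C)ccc1F | starting material
12 | 1-(5-fluoro-4-methoxy-2-methylphenyl)ethan-1-one | CC(=O)c1cc(F)c(OC)cc1C | intermediate
13 | (3E)-4-(5-fluoro-4-methoxy-2-methylphenyl)pent-3-enoic acid | C/C(=C\CC(=O)O)c1cc(F)c(OC)cc1C | intermediate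
14 | (4S)-4-(5-fluoro-4-methoxy-2-methylphenyl)pentanoic acid | OC(=O)CC[C@H](C)c1cc(F)c(OC)cc1C | intermediate
15 | (4S)-8-fluoro-7-methoxy-4,5-dimethyl-3,4-dihydronaphthalen-1(2H)-one | O=C1CC[C@H](C)c2c1c(F)c(OC)cc2C | intermediate
16 | (4S)-8-fluoro-7-hydroxy-4,5-dimethyl-3,4-dihydronaphthalen-1(2H)-one | O=C1CC[C@H](C)c2c1c(F)c(O)cc2C | intermediate
17 | (4S)-8-fluoro-7-hydroxy-6-iodo-4,5-dimethyl-3,4-dihydronaphthalen-1(2H)-one | O=C1CC[C@H](C)c2c1c(F)c(O)c(I)c2C | intermediate
18 | (4S)-8-fluoro-6-iodo-4,5-dimethyl-7-(prop-2-en-1-yloxy)-3,4-dihydronaphthalen-1(2H)-one | O=C1CC[C@H](C)c2c1c(F)c(OCC=C)c(I)c2C | intermediate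
19 | (5S)-9-fluoro-4,5-dimethyl-3-methylidene-2,3,6,7-tetrahydronaphtho[2,3-b]furan-8(5H)-one | O=C1CC[C@H](C)c2c1c(F)c1OCC(=C)c1c2C | intermediate
20 | (5S)-9-fluoro-3,4,5-trimethyl-6,7-dihydronaphtho[2,3-b]furan-8(5H)-one | O=C1CC[C@H](C)c2c1c(F)c1occ(C)c1c2C | intermediate
21 | (5S)-9-fluoro-3,4,5-trimethyl-8-methylidene-5,6,7,8-tetrahydronaphtho[2,3-b]furan | C=C1CC[C@H](C)c2c1c(F)c1occ(C)c1c2C | intermediate
22 | 9-{[(5S,8R)-9-fluoro-3,4,5-trimethyl-5,6,7,8-tetrahydronaphtho[2,3-b]furan-8-yl]methyl}-9-borabicyclo[3.3.1]nonane | C1CCC2CCCC1B2C[C@@H]1CC[C@H](C)c3c1c(F)c1occ(C)c1c3C | intermediate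
23 | [(5S,8R)-9-fluoro-3,4,5-trimethyl-5,6,7,8-tetrahydronaphtho[2,3-b]furan-8-yl]methanol | OC[C@@H]1CC[C@H](C)c2c1c(F)c1occ(C)c1c2C | intermediate
24 | (5S,8R)-9-fluoro-3,4,5-trimethyl-5,6,7,8-tetrahydronaphtho[2,3-b]furan-8-carbaldehyde | O=C[C@@H]1CC[C@H](C)c2c1c(F)c1occ(C)c1c2C | intermediate
25 | (2R,4R)-2-[(5S,8R)-9-fluoro-3,4,5-trimethyl-5,6,7,8-tetrahydronaphtho[2,3-b]furan-8-yl]-8-methoxy-4,6-dimethyl-7-[(3E)-pent-3-en-1-yl]-4H-1,3-benzodioxine | C/C=C/CCc1c(C)cc2c(c1OC)O[C@H]([C@@H]1CC[C@H](C)c3c1c(F)c1occ(C)c1c3C)O[C@@H]2C | intermediate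
26 | potassium (2R,3R)-2-[(5S,8R)-9-fluoro-3,4,5-trimethyl-5,6,7,8-tetrahydronaphtho[2,3-b]furan-8-yl]-7-methoxy-3,5-dimethyl-6-[(3E)-pent-3-en-1-yl]-2,3-dihydro-1-benzofuran-3-olate | C/C=C/CCc1c(C)cc2c(c1OC)O[C@H]([C@@H]1CC[C@H](C)c3c1c(F)c1occ(C)c1c3C)[C@]2(C)[O-].[K+] | intermediate
27 | O-methyl ether of the target: cis-fused 2,3-dihydrobenzofuran (7-OMe, 5-CH3, 6-[(3E)-pent-3-enyl], 3-CH3; C2 R, C3 R) whose C3 oxygen is bonded to position 9 and whose C2 is bonded to position 8 (R) of the (5S)-3,4,5-trimethyl-5,6,7,8-tetrahydronaphtho[2,3-b]furan | C/C=C/CCc1c(C)cc2c(c1OC)O[C@@H]1[C@@H]3CC[C@H](C)c4c3c(c3occ(C)c3c4C)O[C@]21C | intermediate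
28 | CNP0281983.1: as 27 with the free phenol (OH) in place of OMe | C/C=C/CCc1c(C)cc2c(c1O)O[C@@H]1[C@@H]3CC[C@H](C)c4c3c(c3occ(C)c3c4C)O[C@]21C | target

**Step count and risks**

Total step count: 21. Longest linear sequence: 14 steps (11 → 28; steps 8–18, then 19–21).

Steps most likely to fail:

1. Step 20 (proposed new method). What may go wrong: lithiation at a benzylic CH2 or CH3 of ring A instead of the α-oxy position; recombination of the radical pair on the wrong face (methyl cis to the tetralinyl group, after which the alkoxide cannot reach ring B); partial loss of configuration at the migrating carbon; slow fluoride displacement on the electron-rich ring. The fallback uses known chemistry and sets out from 9 and 23. Mitsunobu etherification (PPh3, DIAD, THF) should give the aryl alkyl ether F1. Irradiation at 350 nm in benzene should then bring about δ-hydrogen abstraction by the ketone triplet and closure of the 1,5-biradical (Norrish–Yang-type photocyclisation of an o-alkoxyaryl ketone) to the 3-hydroxy-2,3-dihydrobenzofuran F2, with hydroxyl and tetralinyl expected cis. KHMDS in THF/DMPU at 65 °C closes the chroman ring by SNAr, and the route is rejoined at 27. In this fallback the C2 configuration is not relayed, so the C2-epimeric series has to be removed by chromatography.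

2. Step 17. What may go wrong: poor facial discrimination in the hydroboration, because the controlling methyl group is 1,4 to the reacting carbon, so the trans alcohol forms as well. The fallback sets out from 20 and replaces substrate control by catalyst control. KHMDS and PhNTf2 (THF, −78 °C) should give the enol triflate F3. Hydroxycarbonylation (Pd(OAc)2, dppp, CO, H2O, Et3N, DMF) should give the unsaturated acid F4. Hydrogenation with Ru(OAc)2(BINAP) (BINAP enantiomer matched to the 8R centre; H2, MeOH) should give the cis acid F5. LiAlH4 in THF reduces it to 23, where the route is rejoined.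

3. Step 19. What may go wrong: enolisation of the α-aryl aldehyde (loss of the 8R centre) and acid-induced ionisation of the electron-rich benzylic alcohol (o-quinone methide formation, loss of the R carbinol centre) under the protic, equilibrating conditions. The fallback sets out from 10. Silylation (TMSCl, Et3N, CH2Cl2) should give the bis(trimethylsilyl) ether F6. This is combined with 24 and catalytic TMSOTf in CH2Cl2 at −78 °C, an aprotic silyl-transfer acetalisation with no free Brønsted acid or water, and the route is rejoined at 25.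

Further compounds
F1 | step 20 | 1-{2-{[(5S,8R)-9-fluoro-3,4,5-trimethyl-5,6,7,8-tetrahydronaphtho[2,3-b]furan-8-yl]methoxy}-3-methoxy-5-methyl-4-[(3E)-pent-3-en-1-yl]phenyl}ethan-1-one | C/C=C/CCc1c(C)cc(C(C)=O)c(OC[C@@H]2CC[C@H](C)c3c2c(F)c2occ(C)c2c3C)c1OC
F2 | step 20 | (2R,3R)-2-[(5S,8R)-9-fluoro-3,4,5-trimethyl-5,6,7,8-tetrahydronaphtho[2,3-b]furan-8-yl]-7-methoxy-3,5-dimethyl-6-[(3E)-pent-3-en-1-yl]-2,3-dihydro-1-benzofuran-3-ol | C/C=C/CCc1c(C)cc2c(c1OC)O[C@H]([C@@H]1CC[C@H](C)c3c1c(F)c1occ(C)c1c3C)[C@]2(C)O
F3 | step 17 | (5S)-9-fluoro-3,4,5-trimethyl-5,6-dihydronaphtho[2,3-b]furan-8-yl trifluoromethanesulfonate | O=S(=O)(OC1=CC[C@H](C)c2c1c(F)c1occ(C)c1c2C)C(F)(F)F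
F4 | step 17 | (5S)-9-fluoro-3,4,5-trimethyl-5,6-dihydronaphtho[2,3-b]furan-8-carboxylic acid | OC(=O)C1=CC[C@H](C)c2c1c(F)c1occ(C)c1c2C
F5 | step 17 | (5S,8R)-9-fluoro-3,4,5-trimethyl-5,6,7,8-tetrahydronaphtho[2,3-b]furan-8-carboxylic acid | OC(=O)[C@@H]1CC[C@H](C)c2c1c(F)c1occ(C)c1c2C
F6 | step 19 | trimethyl{(1R)-1-{3-methoxy-5-methyl-4-[(3E)-pent-3-en-1-yl]-2-[(trimethylsilyl)oxy]phenyl}ethoxy}silane | C/C=C/CCc1c(C)cc([C@@H](C)O[Si](C)(C)C)c(O[Si](C)(C)C)c1OC
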